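- A leftover started me off: at 40.0 min the south-east run still held 52.3 % of its E unturned, yet J had gained 20 percentage points in the first 5.00 min and 3.4 points in the last 15.0 min.

| flask | E | Q | G | temperature | remark | time |
|---|---|---|---|---|---|---|
| south-east | 0.50 M | 0.60 M | 0.50 mM | 60 °C | the very flask that is asked about, followed so far |  |
| north | 0.50 M | 0.40 M | 0.50 mM | 45 °C | run made earlier |  |
| flask | 0.50 M | 0.600 M | 0.50 mM | 60 °C |  | 50 min |

| south-east: time / min | south-east: J / % | north: time / min | north: J / % |
|---|---|---|---|
| 5.00 | 20.0 | 3.00 | 3.9 |
| 15.0 | 37.1 | 8.00 | 8.5 |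
| 25.0 | 44.3 | 12.0 | 11.6 |
| 40.0 | 47.7 | 20.0 | 17.0 |

(scatter of a reading: 0.3 percentage points)

- autumn: at 50 min add G, 50.0 % of the amount charged, then wait 1.5 h
- midnight: at 50 min raise the temperature by 10 K, then wait 1.5 h
- winter: change nothing and wait 1.5 h more
- noon: at 50 min add Q, 50.0 % of the amount charged, then wait 1.5 h
- dusk: at 50 min take out 90 % of the J then present, then wait 1.5 h

- J, in percent of the E first charged, at 50 min
- the option that brings most further J ("none" if no option brings more than 2 percentage points) (autumn / midnight / winter / noon / dusk / none)
- J present, with what was taken out counted in, in percent of the E first charged, after winter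
- J present, with what was taken out counted in, in percent of the E first charged, after dusk

- Had each J cost one Q, [Q] in the south-east run would still have stood at 0.361 M at that last reading. The readings could not prove what slowed the run, but I took it that Q was also lost by a second way that needed no G, which made Q the limiting reagent.
- Treating the 0.60 M of Q in the south-east run as used by 40.0 min, an assumption of mine, I had two amounts: the Q that became J, 0.239 M, and the Q lost otherwise, 0.361 M. Their ratio, the Q odds, 0.660, is a selectivity read from that one reading: Q turned into J per Q lost, the two rates averaged over the run.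
- I expected the south-east flask at 50 min to stand a little above its last reading. Noon's added Q, 0.300 M, would meet about 0.261 M of E, a ratio of 1.15 against 1.20 at the charge, so I kept the odds and reckoned a gain of 24 points. The other options add no Q, so I chose noon.
- The forecast read the stall differently, “The limit is therefore equilibrium, not kinetics”, and gave 48.4 % now, 49 % after winter, 67.1 % after dusk, and dusk as best.
- The south-east flask gave 48.7 % at 50 min, with Q at 1.04 % of its charge. Noon brought 28 points, and dusk and winter 1.2 points each, leaving 49.9 % after dusk and 49.9 % after winter.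

    E + D → L (k = 300 L mol⁻¹ min⁻¹, Ea = 63.0 kJ mol⁻¹)
    L → G + J (k = 270 min⁻¹, Ea = 66.0 kJ mol⁻¹)
    Q + G ⇌ D (K = 1.70 L mol⁻¹, k = 2200 L mol⁻¹ min⁻¹, Ea = 36.0 kJ mol⁻¹, ΔH = 31.0 kJ mol⁻¹)
    2 Q → Z (k = 0.180 L mol⁻¹ min⁻¹, Ea = 75.0 kJ mol⁻¹)
    (constants at 60 °C)

- The neighbour flask was the same recipe with 2.0 × 10⁻⁴ M of G. Scaling the odds with G gave 0.264, hence J at 25.1 % of the E charged. At 50 min that neighbour flask held Q at 3.2 % of its charge and J at 29.0 %.

The readings are calculated with constants of no real substance; the scatter is artificial.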